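## The problem

The target is an unsymmetrical dimer of two lignan units. One half is a 1-aryltetralin (ring B fused to C1'–C4') with three contiguous stereocentres: C1' (S, carrying ring D), C2' (S, CH2OH) and C3' (S, a tertiary carbinol that also carries CH2OH). The other half is a 2-aryltetrahydrofuran (O1, C2–C5) with C2 (S, ring C), C3 (R, CH2OH) and C4 (S, a tertiary carbinol carrying the benzyl group of ring A). Rings C and D are joined by a biaryl bond whose two carbons each lie ortho to a phenol. The two stereotriads are too far apart to influence each other, so each needs its own source of absolute configuration, which argues for making the halves separately and joining them late. Inside each triad there is leverage: C1' can fix C2' and C3' if the carbocycle closes through an ordered transition state, and C3 dictates C2 (trans, under thermodynamic control) and one face of C4. The fragile points are the C2–O1 bond (a para-oxygenated benzylic ether that acid ionises and hydrogenolysis can cut), the two tertiary β-hydroxy arrangements at the carbonyl stage, and four electron-rich phenols that must stay masked to the end. Ring A is 3-hydroxy-4-methoxyphenyl, not a guaiacyl ring, so it cannot come from the same bromophenol as the other rings. The enabling feature is that C2'–C3' is an aldol bond between an ester α-carbon (C2') and a benzyl alkoxymethyl ketone (C3'), while C1' is the β-carbon of that ester and bears rings B and D. Hydride delivery to a β,β-diaryl acrylate therefore creates C1' and, at the same moment, the C2' enolate that no base could form beside the more acidic ketone protons.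

## Retrosynthesis

**36 from 35.** The last operation removes six O-benzyl groups (four phenols, the C3 and C3' hydroxymethyl groups). One protecting group throughout means one final step; hexabenzyl ether 35 has the complete skeleton and all six stereocentres.

**35 from 19 and 33.** The ring C–ring D bond is cut. This is the only cut that separates the two stereotriads, and it turns both halves into aryl bromides that descend from one aldehyde, 2. An oxidative phenol coupling would give homodimers. Carrying a preformed biaryl through the tetralin synthesis would require an aldehyde mask on ring C beside the ketone ketal on ring B, two acetals that cannot be told apart reliably. The forward reaction must couple two aryl bromides that each have one ortho benzyloxy group: borylation of 33 to 34, then cross-coupling with 19.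

**19 from 18 from 16 (key disconnection).** After adjusting C2'–CH2OH to the ester 18, the C2'–C3' bond and the C1'–H bond are cut together. Precursor 16 is an achiral diaryl acrylate with a tethered ketone, so three stereocentres and the ring are exchanged for one alkene geometry. A Friedel–Crafts closure at C1'–C8a' would need the C2'/C3' centres made beforehand. A base-mediated aldol fails because the benzylic ketone protons are more acidic than the ester protons. The forward reaction must add hydride at C1' enantioselectively, form the C2' enolate only there, and close onto the ketone faster than the ketone is reduced.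

**16 from 15, and 15 from 5 and 14.** Ketone 16 is unmasked from ketal 15. The C1'–ring B bond of 15 is cut to aryl propiolate 5 and boronic acid 14. A syn-hydroarylation gives a single alkene isomer (ring B trans to the ester), which the enantioselective step depends on; a Heck arylation of a cinnamate or an olefination of a diaryl ketone would risk isomer mixtures. The ketal is needed only for the organolithium step that makes 14, and it is the only acetal in 15.

**14 from 11, 10, 7 and 6.** The C–B bond of 14 comes from bromide 11 and 11 from ketone 10. Ketone 10 is cut at the CH2–CO bond to arylacetic acid 7 and ester 8 (a decarboxylative Claisen condensation), and 7 comes from 6 by bromination para to the methoxy group. Acid 6 is the O-benzyl ether of homovanillic acid.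

**5 from 3, 2 and 1.** The ester carbon of 5 is cut from alkyne 3, the alkyne from aldehyde 2, and 2 is the benzyl ether of 5-bromovanillin 1. The bromine must survive, so no step uses an alkyllithium.

**33 from 29 and 32.** The bond between the C4 benzyl carbon and ring A is cut. The aryl Grignard reagent 32 (from 31, from 30) opens spiro-epoxide 29 at its CH2 terminus. The cut avoids adding a benzyl nucleophile to a C4 ketone, which would enter anti to the C3 substituent and give the wrong C4 epimer. It also corrects the ring: 30 is the 5-bromo isomer of bromoguaiacol.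

**29 from 28 from 27.** The epoxide oxygen is removed to give the exocyclic alkene 28; the forward epoxidation must occur anti to the C3 substituent. The O1–C2 bond of 28 is cut to diol 27. The forward acid-mediated closure passes through the benzylic cation and sets C2 trans to C3 whichever C2 epimer is used, and no nucleophilic arene is present at this stage.

**27 from 26, and 26 from 2 and 23.** Diol 27 is the reduction product of α-methylene lactone 26, and the C2–C3 bond of 26 is cut to aldehyde 2 and allylic bromide 23. The forward reaction is a catalytic asymmetric 2-(alkoxycarbonyl)allylation that brings in C3, C4, C5 and both CH2O groups at once; only the C3 configuration has to be right. Bromide 23 comes in two steps from aldehyde 20 and acrylate 21 through adduct 22.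

## Roads not taken

**Alternative 1:** The cut is O1–C2, made last on the assembled skeleton. Anodic oxidation of the single free phenol on ring C, with a pyridine base at a carbon anode, would give a para-quinone methide at C2, and the C5 hydroxyl would capture it to give tri-O-benzyl ether A1.
- **Merits.** No acid is used, so the cation cannot be diverted into a second tetralin by ring A. C2 is set trans to C3 by the same thermodynamic preference the chosen plan uses. Only three benzyl groups remain to be removed.
- **Weak points.** The substrate holds three other alkoxy-substituted arenes and the doubly benzylic C1'–H, all oxidisable within a narrow potential window. Its open chain must already carry C3 and the C4 tertiary carbinol, with no ring to help control C4.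
- **Comparison.** A1 is as good as the chosen plan for C2 and better in protecting-group economy. The chosen plan closes the tetrahydrofuran early on a simple aryl bromide, where chemoselectivity is not in question, and sets C4 on a ring.

**Alternative 2:** The cut is C1'–C8a'. The substrate would contain two tetrahydrofurans; trifluoroacetic acid would ionise the C1'–O bond of the one on ring D, and the pendant guaiacyl ring would close the carbocycle to give bis-pivalate A2.
- **Merits.** This follows the known acid rearrangement of 4-hydroxy-4-benzyl-2-aryltetrahydrofurans into aryltetralins. C1' is set under thermodynamic control and no chiral catalyst is needed for the tetralin; in that respect it is more secure than a ligand-controlled hydride addition.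
- **Weak points.** Two complete tetrahydrofurans, with six stereocentres and two tertiary carbinols, must be built before the switch, which doubles the hardest part. The two benzyl rings differ (guaiacyl against isovanillyl), so no dimerisation shortcut exists. Selectivity between two similar benzylic ethers rests on telling four phenols apart as two pivalates and two free phenols.
- **Comparison.** The chosen plan makes the tetralin in one catalytic step from an achiral alkene and builds only one tetrahydrofuran. It accepts a less certain chemoselectivity in that step.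

**Alternative 3:** The cut is C3–C4. Cp2TiCl, a trivalent titanium reagent, would open a terminal epoxide to the C3 radical, which would cyclise 5-exo-dig onto a propargyl ether alkyne to give benzylidenetetrahydrofuran A3.
- **Merits.** Ring A arrives with the alkyne, so no Grignard step is needed. The ring and the C3 hydroxymethyl group form in one step with the usual 2,3-trans preference. For the tetrahydrofuran half this is about two steps shorter than the chosen sequence.
- **Weak points.** The radical erases C3, so absolute configuration must come from an enantioenriched C2 ether made by an extra asymmetric step. The reagent is stoichiometric. C4 then needs a face-selective epoxidation of a trisubstituted aryl alkene and a regioselective reductive opening at a benzylic carbon, under conditions that also threaten the C2–O1 bond. In A3 the second ring carries a masked aldehyde, which brings back the acetal problem at the copper hydride stage.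
- **Comparison.** The chosen plan is longer here. In return it sets C3 in a catalytic C–C bond formation, opens its epoxide at an unambiguous CH2, and keeps the two halves independent until the coupling.

Key step: step 10

Remark on the chemistry: ring A is 3-hydroxy-4-methoxyphenyl, so its organometallic precursor is 5-bromo-2-methoxyphenol (30); the 4-bromo isomer would give the 4-hydroxy-3-methoxy ring.

Remark on the chemistry: the ligand hands written in steps 10 and 14 are assigned by analogy with simpler substrates of the same reaction classes; both enantiomers of each ligand are available, so the assignment does not change the route.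

## Steps

Step 1
Reactants: 1 5-bromovanillin (3-bromo-4-hydroxy-5-methoxybenzaldehyde)
Product: 2 4-(benzyloxy)-3-bromo-5-methoxybenzaldehyde
Conditions: BnBr, K2CO3, DMF, 60 °C
Reagents that add atoms: benzyl bromide, BrCc1ccccc1
Why: Williamson etherification of the phenoxide; the benzyl ether lasts to step 21, and aldehyde 2 serves both ring D (steps 2–3) and ring C (step 14).

Step 2
Reactants: 2 4-(benzyloxy)-3-bromo-5-methoxybenzaldehyde
Product: 3 2-(benzyloxy)-1-bromo-5-ethynyl-3-methoxybenzene
Conditions: dimethyl (1-diazo-2-oxopropyl)phosphonate, K2CO3, MeOH, rt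
Reagents that add atoms: dimethyl (1-diazo-2-oxopropyl)phosphonate, CC(=O)C(=[N+]=[N-])P(=O)(OC)OC
Why: Ohira–Bestmann variant of the Seyferth–Gilbert homologation; the diazophosphonate freed by methanolysis olefinates the non-enolisable aldehyde and the diazoalkene loses N2 to give the alkyne, with no organolithium that could attack the aryl bromide.

Step 3
Reactants: 3 2-(benzyloxy)-1-bromo-5-ethynyl-3-methoxybenzene
Product: 5 ethyl 3-[4-(benzyloxy)-3-bromo-5-methoxyphenyl]prop-2-ynoate, via lithium acetylide 4 (not isolated)
Conditions: LiHMDS, THF, −78 °C; then ClCO2Et, −78 → 0 °C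
Reagents that add atoms: ethyl chloroformate, CCOC(=O)Cl
Why: Deprotonation of the terminal alkyne and C-acylation of the acetylide; the silylamide base does not undergo halogen–metal exchange with the aryl bromide.

Step 4
Reactants: 6 2-[4-(benzyloxy)-3-methoxyphenyl]acetic acid
Product: 7 2-[4-(benzyloxy)-2-bromo-5-methoxyphenyl]acetic acid
Conditions: NBS, MeCN, 0 °C → rt
Reagents that add atoms: N-bromosuccinimide, O=C1CCC(=O)N1Br
Why: Electrophilic aromatic bromination; the position para to the methoxy group is the most activated open site (the position para to the benzyloxy group is occupied), as in the bromination of other 3,4-dialkoxyphenylacetic acids.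

Step 5
Reactants: 7 2-[4-(benzyloxy)-2-bromo-5-methoxyphenyl]acetic acid; 8 methyl 2-(benzyloxy)acetate
Product: 10 1-(benzyloxy)-3-[4-(benzyloxy)-2-bromo-5-methoxyphenyl]propan-2-one, via keto acid 9 (not isolated)
Conditions: LiHMDS (3.1 equiv), THF, −78 °C; 8, −78 → 0 °C; then 2 M HCl, 50 °C
Reagents that add atoms: none
Why: Decarboxylative Claisen (Ivanov-type) condensation: the enediolate of 7 is C-acylated by ester 8 and keto acid 9 loses CO2 on acidification, giving the benzyl alkoxymethyl ketone in one operation.

Step 6
Reactants: 10 1-(benzyloxy)-3-[4-(benzyloxy)-2-bromo-5-methoxyphenyl]propan-2-one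
Product: 11 2-[(benzyloxy)methyl]-2-[4-(benzyloxy)-2-bromo-5-methoxybenzyl]-1,3-dioxolane
Conditions: HOCH2CH2OH, p-TsOH·H2O (cat.), toluene, reflux (Dean–Stark)
Reagents that add atoms: ethane-1,2-diol, OCCO
Why: Acid-catalysed ketalisation with azeotropic removal of water masks the ketone and its acidic benzylic protons for the organolithium step; it is the only acetal the route ever carries, so its removal needs no selectivity.

Step 7
Reactants: 11 2-[(benzyloxy)methyl]-2-[4-(benzyloxy)-2-bromo-5-methoxybenzyl]-1,3-dioxolane
Product: 14 [5-(benzyloxy)-2-({2-[(benzyloxy)methyl]-1,3-dioxolan-2-yl}methyl)-4-methoxyphenyl]boronic acid, via aryllithium 12 (not isolated), via lithium triisopropoxyborate 13 (not isolated)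
Conditions: n-BuLi, THF, −78 °C; B(OiPr)3, −78 °C → rt; aq. NH4Cl
Reagents that add atoms: triisopropyl borate, CC(C)OB(OC(C)C)OC(C)C; water, O
Why: Bromine–lithium exchange at −78 °C outruns benzylic deprotonation; the borate traps the aryllithium and the weakly acidic work-up hydrolyses the ate complex without touching the dioxolane.

Step 8
Reactants: 5 ethyl 3-[4-(benzyloxy)-3-bromo-5-methoxyphenyl]prop-2-ynoate; 14 [5-(benzyloxy)-2-({2-[(benzyloxy)methyl]-1,3-dioxolan-2-yl}methyl)-4-methoxyphenyl]boronic acid
Product: 15 ethyl (2E)-3-[4-(benzyloxy)-3-bromo-5-methoxyphenyl]-3-[5-(benzyloxy)-2-({2-[(benzyloxy)methyl]-1,3-dioxolan-2-yl}methyl)-4-methoxyphenyl]prop-2-enoate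
Conditions: CuOAc (3 mol %), MeOH/THF, 28 °C
Reagents that add atoms: none
Why: Copper-catalysed hydroarylation of an aryl propiolate with an arylboronic acid: the arylcopper adds syn across the alkyne (aryl to the β-carbon, copper α to the ester) and methanol protonates the alkenylcopper with retention. Ring B and the new hydrogen are therefore cis, which puts ring B trans and ring D cis to the ester in one alkene isomer; the aryl bromide is inert to monovalent copper at this temperature.

Step 9
Reactants: 15 ethyl (2E)-3-[4-(benzyloxy)-3-bromo-5-methoxyphenyl]-3-[5-(benzyloxy)-2-({2-[(benzyloxy)methyl]-1,3-dioxolan-2-yl}methyl)-4-methoxyphenyl]prop-2-enoate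
Product: 16 ethyl (2E)-3-[4-(benzyloxy)-3-bromo-5-methoxyphenyl]-3-{5-(benzyloxy)-2-[3-(benzyloxy)-2-oxopropyl]-4-methoxyphenyl}prop-2-enoate
Conditions: 2 M HCl, THF, 50 °C
Reagents that add atoms: water, O
Why: Acid hydrolysis of the only acetal in the molecule; the hindered diaryl acrylate, benzyl ethers and aryl bromide are stable to aqueous acid, and the ketone is released one step before it is used.

Step 10
Reactants: 16 ethyl (2E)-3-[4-(benzyloxy)-3-bromo-5-methoxyphenyl]-3-{5-(benzyloxy)-2-[3-(benzyloxy)-2-oxopropyl]-4-methoxyphenyl}prop-2-enoate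
Product: 18 ethyl (1S,2R,3S)-7-(benzyloxy)-1-[4-(benzyloxy)-3-bromo-5-methoxyphenyl]-3-[(benzyloxy)methyl]-3-hydroxy-6-methoxy-1,2,3,4-tetrahydronaphthalene-2-carboxylate, via silyl ether 17 (not isolated)
Conditions: Cu(OAc)2 (5 mol %), (R)-DTBM-SEGPHOS (5.5 mol %), (EtO)2MeSiH (3 equiv), toluene, 0 °C → rt; then NH4F, MeOH
Reagents that add atoms: none
Why: The silane reduces Cu(OAc)2 to the ligated monovalent copper hydride, which adds across the acrylate with hydride going to the diaryl-substituted C1' and copper to the C2' enolate; the closest known reaction type is the copper hydride catalysed enantioselective reductive aldol cyclisation of β,β-disubstituted enones and of enoates tethered to ketones. The enolate forms only at C2', although the benzylic ketone protons are far more acidic, which no base-mediated aldol could achieve. It adds to the tethered ketone in a 6-(enolexo)-exo-trig closure that forms C2'–C3' and the six-membered ring, and σ-bond metathesis of the copper aldolate with the silane gives silyl ether 17 and returns the hydride. C1' is set by the ligand, which distinguishes the twisted, ortho-substituted ring B (trans to the ester) from the unhindered ring D. C2' and C3' follow from C1' in a chair-like copper-chelated transition state with the C1' aryl equatorial, so the ester ends trans to that aryl and cis to the new hydroxyl, with the benzyloxymethyl group equatorial. The step needs conjugate addition to win over 1,2-hydrosilylation of the ketone; the enoate is the conjugated acceptor and the ketone is consumed intramolecularly as soon as the enolate exists. The aryl bromide and benzyl ethers are inert to copper hydride, and fluoride work-up frees the tertiary alcohol.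

Step 11
Reactants: 18 ethyl (1S,2R,3S)-7-(benzyloxy)-1-[4-(benzyloxy)-3-bromo-5-methoxyphenyl]-3-[(benzyloxy)methyl]-3-hydroxy-6-methoxy-1,2,3,4-tetrahydronaphthalene-2-carboxylate
Product: 19 (1S,2S,3S)-7-(benzyloxy)-1-[4-(benzyloxy)-3-bromo-5-methoxyphenyl]-3-[(benzyloxy)methyl]-2-(hydroxymethyl)-6-methoxy-1,2,3,4-tetrahydronaphthalen-3-ol
Conditions: LiAlH4, THF, 0 °C
Reagents that add atoms: none
Why: Hydride reduction of the hindered ester to the primary alcohol; the aluminium alkoxide of the tertiary carbinol should not undergo retro-aldol cleavage at 0 °C, and the aryl bromide and stereocentres are untouched (the C2' descriptor changes only through the priority rules).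

Step 12
Reactants: 20 2-(benzyloxy)acetaldehyde; 21 methyl acrylate
Product: 22 methyl 4-(benzyloxy)-3-hydroxy-2-methylidenebutanoate (racemic)
Conditions: DABCO (0.5 equiv), MeOH, rt
Reagents that add atoms: none
Why: Morita–Baylis–Hillman reaction of an unhindered α-alkoxy aldehyde with an acrylate; the carbinol centre is of no consequence because step 13 removes it.

Step 13
Reactants: 22 methyl 4-(benzyloxy)-3-hydroxy-2-methylidenebutanoate
Product: 23 methyl (2Z)-4-(benzyloxy)-2-(bromomethyl)but-2-enoate
Conditions: NBS, Me2S, CH2Cl2, 0 °C → rt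
Reagents that add atoms: N-bromosuccinimide, O=C1CCC(=O)N1Br
Why: The Baylis–Hillman alcohol is activated as an alkoxysulfonium ion and bromide attacks in the SN2' sense, giving the transposed allylic bromide as the thermodynamically preferred isomer with the alkoxymethyl group trans to the ester.

Step 14
Reactants: 2 4-(benzyloxy)-3-bromo-5-methoxybenzaldehyde; 23 methyl (2Z)-4-(benzyloxy)-2-(bromomethyl)but-2-enoate
Product: 26 (4R,5R)-5-[4-(benzyloxy)-3-bromo-5-methoxyphenyl]-4-[(benzyloxy)methyl]-3-methylidenedihydrofuran-2(3H)-one, via trimethylsilyl ether 24 (not isolated), via hydroxy ester 25 (not isolated)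
Conditions: CrCl2 (10 mol %), (R,R)-3,6-diphenyl-1,8-bis(4-isopropyl-4,5-dihydrooxazol-2-yl)-9H-carbazole (12 mol %), Mn, TMSCl, iPr2NEt, THF, rt; then 1 M HCl, THF
Reagents that add atoms: none
Why: Catalytic asymmetric Nozaki–Hiyama–Kishi 2-(alkoxycarbonyl)allylation: divalent chromium inserts into the allylic bromide, the ligated allylchromium adds to the aldehyde through its γ-carbon in a chair transition state (syn adduct from this reagent geometry), TMSCl releases silyl ether 24 and manganese returns chromium to the divalent state. The tridentate ligand selects the aldehyde face and so fixes the future C3 (C4 of lactone 26, R), the only centre of this step that reaches the target; acid work-up desilylates and lactonises to the cis-lactone, which can be freed from minor isomers. The aryl bromide does not react with chromium in the absence of nickel.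

Step 15
Reactants: 26 (4R,5R)-5-[4-(benzyloxy)-3-bromo-5-methoxyphenyl]-4-[(benzyloxy)methyl]-3-methylidenedihydrofuran-2(3H)-one
Product: 27 (1R,2R)-1-[4-(benzyloxy)-3-bromo-5-methoxyphenyl]-2-[(benzyloxy)methyl]-3-methylidenebutane-1,4-diol
Conditions: DIBAL-H (4 equiv), CH2Cl2, −78 → 0 °C; aq. Rochelle salt
Reagents that add atoms: none
Why: DIBAL-H reduces the α-methylene lactone in the 1,2-sense through the lactol to the 2-methylene-1,4-diol; no stereocentre is touched.

Step 16
Reactants: 27 (1R,2R)-1-[4-(benzyloxy)-3-bromo-5-methoxyphenyl]-2-[(benzyloxy)methyl]-3-methylidenebutane-1,4-diol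
Product: 28 (2S,3R)-2-[4-(benzyloxy)-3-bromo-5-methoxyphenyl]-3-[(benzyloxy)methyl]-4-methylidenetetrahydrofuran
Conditions: BF3·OEt2 (0.3 equiv), CH2Cl2, −20 → 0 °C
Reagents that add atoms: none
Why: Acid-mediated cycloetherification through the benzylic cation stabilised by the para benzyloxy group; the primary allylic hydroxyl is the only nucleophile that can close a five-membered ring. C2 is set trans to the C3 substituent under equilibrating conditions, so the C2 configuration of 27 is inverted and either C2 epimer converges on 28; no electron-rich arene is yet present to intercept the cation.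

Step 17
Reactants: 28 (2S,3R)-2-[4-(benzyloxy)-3-bromo-5-methoxyphenyl]-3-[(benzyloxy)methyl]-4-methylidenetetrahydrofuran
Product: 29 (3R,6S,7R)-6-[4-(benzyloxy)-3-bromo-5-methoxyphenyl]-7-[(benzyloxy)methyl]-1,5-dioxaspiro[2.4]heptane
Conditions: mCPBA, NaHCO3, CH2Cl2, 0 °C
Reagents that add atoms: 3-chloroperoxybenzoic acid, OOC(=O)c1cccc(Cl)c1
Why: Peracid epoxidation of the exocyclic 1,1-disubstituted alkene from the face opposite the adjacent C3 benzyloxymethyl group places the oxygen trans to it, which is the configuration of the C4 carbinol; the buffer protects the benzylic ether from the acid by-product.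

Step 18
Reactants: 30 5-bromo-2-methoxyphenol
Product: 31 2-(benzyloxy)-4-bromo-1-methoxybenzene
Conditions: BnBr, K2CO3, DMF, 60 °C
Reagents that add atoms: benzyl bromide, BrCc1ccccc1
Why: Williamson etherification; this bromophenol isomer gives the 3-benzyloxy-4-methoxyphenyl pattern of ring A.

Step 19
Reactants: 31 2-(benzyloxy)-4-bromo-1-methoxybenzene; 29 (3R,6S,7R)-6-[4-(benzyloxy)-3-bromo-5-methoxyphenyl]-7-[(benzyloxy)methyl]-1,5-dioxaspiro[2.4]heptane
Product: 33 (3S,4R,5S)-5-[4-(benzyloxy)-3-bromo-5-methoxyphenyl]-3-[3-(benzyloxy)-4-methoxybenzyl]-4-[(benzyloxy)methyl]tetrahydrofuran-3-ol, via arylmagnesium bromide 32 (not isolated)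
Conditions: Mg, THF (31 → 32); then 29, CuI (10 mol %), THF, −30 → 0 °C; aq. NH4Cl
Reagents that add atoms: none
Why: Copper-catalysed SN2 opening of the spiro-epoxide by the aryl Grignard reagent at the unsubstituted CH2 terminus forms the benzylic C–C bond and leaves the C4–O bond, and so the configuration from step 17, untouched; the ring C bromide does not exchange with the arylmagnesium reagent at low temperature.

Step 20
Reactants: 33 (3S,4R,5S)-5-[4-(benzyloxy)-3-bromo-5-methoxyphenyl]-3-[3-(benzyloxy)-4-methoxybenzyl]-4-[(benzyloxy)methyl]tetrahydrofuran-3-ol; 19 (1S,2S,3S)-7-(benzyloxy)-1-[4-(benzyloxy)-3-bromo-5-methoxyphenyl]-3-[(benzyloxy)methyl]-2-(hydroxymethyl)-6-methoxy-1,2,3,4-tetrahydronaphthalen-3-ol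
Product: 35 hexabenzyl ether of the target (benzyl on the four phenols and on the C3 and C3' hydroxymethyl oxygens), via pinacol boronate 34 (not isolated)
Conditions: B2pin2, KOAc, PdCl2(dppf) (3 mol %), 1,4-dioxane, 90 °C; then 19, Pd(OAc)2 (5 mol %), SPhos (10 mol %), K3PO4 (aq.), 90 °C
Reagents that add atoms: none
Why: One-pot Miyaura borylation of 33 and Suzuki–Miyaura coupling with bromide 19 joins ring C to ring D; each partner has one ortho benzyloxy group, a level of hindrance that dialkylbiarylphosphine–palladium catalysts handle. The free hydroxyl groups and all stereocentres are spectators, and with only two ortho substituents the biaryl has no stable axis.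

Step 21
Reactants: 35 hexabenzyl ether of the target
Product: 36 CNP0252244.1 (target)
Conditions: H2 (1 atm), 10 % Pd/C, EtOAc/MeOH, rt
Reagents that add atoms: none
Why: Hydrogenolysis of the four aryl benzyl ethers and two alkyl benzyl ethers; the reaction is stopped at complete debenzylation because the C2–O1 benzylic ether is cleaved only slowly under neutral conditions. No stereocentre is touched.

## Compound list

1 | 5-bromovanillin (3-bromo-4-hydroxy-5-methoxybenzaldehyde) | COc1cc(C=O)cc(Br)c1O | starting material
2 | 4-(benzyloxy)-3-bromo-5-methoxybenzaldehyde | COc1cc(C=O)cc(Br)c1OCc1ccccc1 | intermediate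
3 | 2-(benzyloxy)-1-bromo-5-ethynyl-3-methoxybenzene | COc1cc(C#C)cc(Br)c1OCc1ccccc1 | intermediate
4 | lithium [4-(benzyloxy)-3-bromo-5-methoxyphenyl]acetylide | [Li+].[C-]#Cc1cc(OC)c(OCc2ccccc2)c(Br)c1 | intermediate (not isolated)
5 | ethyl 3-[4-(benzyloxy)-3-bromo-5-methoxyphenyl]prop-2-ynoate | CCOC(=O)C#Cc1cc(OC)c(OCc2ccccc2)c(Br)c1 | intermediate
6 | 2-[4-(benzyloxy)-3-methoxyphenyl]acetic acid (O-benzylhomovanillic acid) | COc1cc(CC(=O)O)ccc1OCc1ccccc1 | starting material
7 | 2-[4-(benzyloxy)-2-bromo-5-methoxyphenyl]acetic acid | COc1cc(CC(=O)O)c(Br)cc1OCc1ccccc1 | intermediate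
8 | methyl 2-(benzyloxy)acetate | COC(=O)COCc1ccccc1 | starting material
9 | 4-(benzyloxy)-2-[4-(benzyloxy)-2-bromo-5-methoxyphenyl]-3-oxobutanoic acid (racemic) | COc1cc(C(C(=O)O)C(=O)COCc2ccccc2)c(Br)cc1OCc1ccccc1 | intermediate (not isolated)
10 | 1-(benzyloxy)-3-[4-(benzyloxy)-2-bromo-5-methoxyphenyl]propan-2-one | COc1cc(CC(=O)COCc2ccccc2)c(Br)cc1OCc1ccccc1 | intermediate
11 | 2-[(benzyloxy)methyl]-2-[4-(benzyloxy)-2-bromo-5-methoxybenzyl]-1,3-dioxolane | COc1cc(CC2(COCc3ccccc3)OCCO2)c(Br)cc1OCc1ccccc1 | intermediate
12 | [5-(benzyloxy)-2-({2-[(benzyloxy)methyl]-1,3-dioxolan-2-yl}methyl)-4-methoxyphenyl]lithium | COc1cc(CC2(COCc3ccccc3)OCCO2)c([Li])cc1OCc1ccccc1 | intermediate (not isolated)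
13 | lithium [5-(benzyloxy)-2-({2-[(benzyloxy)methyl]-1,3-dioxolan-2-yl}methyl)-4-methoxyphenyl]tri(propan-2-yloxy)borate | [Li+].COc1cc(CC2(COCc3ccccc3)OCCO2)c(cc1OCc1ccccc1)[B-](OC(C)C)(OC(C)C)OC(C)C | intermediate (not isolated)
14 | [5-(benzyloxy)-2-({2-[(benzyloxy)methyl]-1,3-dioxolan-2-yl}methyl)-4-methoxyphenyl]boronic acid | COc1cc(CC2(COCc3ccccc3)OCCO2)c(B(O)O)cc1OCc1ccccc1 | intermediate
15 | ethyl (2E)-3-[4-(benzyloxy)-3-bromo-5-methoxyphenyl]-3-[5-(benzyloxy)-2-({2-[(benzyloxy)methyl]-1,3-dioxolan-2-yl}methyl)-4-methoxyphenyl]prop-2-enoate (ring D cis to the ester) | CCOC(=O)/C=C(\c1cc(OC)c(OCc2ccccc2)c(Br)c1)c1cc(OCc2ccccc2)c(OC)cc1CC1(COCc2ccccc2)OCCO1 | intermediate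
16 | ethyl (2E)-3-[4-(benzyloxy)-3-bromo-5-methoxyphenyl]-3-{5-(benzyloxy)-2-[3-(benzyloxy)-2-oxopropyl]-4-methoxyphenyl}prop-2-enoate | CCOC(=O)/C=C(\c1cc(OC)c(OCc2ccccc2)c(Br)c1)c1cc(OCc2ccccc2)c(OC)cc1CC(=O)COCc1ccccc1 | intermediate (key-step precursor)
17 | ethyl (1S,2R,3S)-7-(benzyloxy)-1-[4-(benzyloxy)-3-bromo-5-methoxyphenyl]-3-[(benzyloxy)methyl]-3-{[diethoxy(methyl)silyl]oxy}-6-methoxy-1,2,3,4-tetrahydronaphthalene-2-carboxylate | COc1cc(cc(Br)c1OCc1ccccc1)[C@H]1c2cc(OCc3ccccc3)c(OC)cc2C[C@@](O[Si](C)(OCC)OCC)(COCc2ccccc2)[C@@H]1C(=O)OCC | intermediate (not isolated)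
18 | ethyl (1S,2R,3S)-7-(benzyloxy)-1-[4-(benzyloxy)-3-bromo-5-methoxyphenyl]-3-[(benzyloxy)methyl]-3-hydroxy-6-methoxy-1,2,3,4-tetrahydronaphthalene-2-carboxylate (aryl trans to ester, hydroxyl cis to ester) | COc1cc(cc(Br)c1OCc1ccccc1)[C@H]1c2cc(OCc3ccccc3)c(OC)cc2C[C@@](O)(COCc2ccccc2)[C@@H]1C(=O)OCC | intermediate (key-step product)
19 | (1S,2S,3S)-7-(benzyloxy)-1-[4-(benzyloxy)-3-bromo-5-methoxyphenyl]-3-[(benzyloxy)methyl]-2-(hydroxymethyl)-6-methoxy-1,2,3,4-tetrahydronaphthalen-3-ol | COc1cc(cc(Br)c1OCc1ccccc1)[C@H]1c2cc(OCc3ccccc3)c(OC)cc2C[C@@](O)(COCc2ccccc2)[C@@H]1CO | intermediate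
20 | 2-(benzyloxy)acetaldehyde | O=CCOCc1ccccc1 | starting material
21 | methyl acrylate | C=CC(=O)OC | starting material
22 | methyl 4-(benzyloxy)-3-hydroxy-2-methylidenebutanoate (racemic) | C=C(C(O)COCc1ccccc1)C(=O)OC | intermediate
23 | methyl (2Z)-4-(benzyloxy)-2-(bromomethyl)but-2-enoate | COC(=O)/C(CBr)=C/COCc1ccccc1 | intermediate
24 | methyl (3R,4R)-4-[4-(benzyloxy)-3-bromo-5-methoxyphenyl]-3-[(benzyloxy)methyl]-2-methylidene-4-[(trimethylsilyl)oxy]butanoate | C=C(C(=O)OC)[C@H](COCc1ccccc1)[C@@H](O[Si](C)(C)C)c1cc(OC)c(OCc2ccccc2)c(Br)c1 | intermediate (not isolated)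
25 | methyl (3R,4R)-4-[4-(benzyloxy)-3-bromo-5-methoxyphenyl]-3-[(benzyloxy)methyl]-4-hydroxy-2-methylidenebutanoate | C=C(C(=O)OC)[C@H](COCc1ccccc1)[C@@H](O)c1cc(OC)c(OCc2ccccc2)c(Br)c1 | intermediate (not isolated)
26 | (4R,5R)-5-[4-(benzyloxy)-3-bromo-5-methoxyphenyl]-4-[(benzyloxy)methyl]-3-methylidenedihydrofuran-2(3H)-one (cis) | C=C1C(=O)O[C@@H](c2cc(OC)c(OCc3ccccc3)c(Br)c2)[C@H]1COCc1ccccc1 | intermediate
27 | (1R,2R)-1-[4-(benzyloxy)-3-bromo-5-methoxyphenyl]-2-[(benzyloxy)methyl]-3-methylidenebutane-1,4-diol | C=C(CO)[C@H](COCc1ccccc1)[C@@H](O)c1cc(OC)c(OCc2ccccc2)c(Br)c1 | intermediate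
28 | (2S,3R)-2-[4-(benzyloxy)-3-bromo-5-methoxyphenyl]-3-[(benzyloxy)methyl]-4-methylidenetetrahydrofuran (2,3-trans) | C=C1CO[C@H](c2cc(OC)c(OCc3ccccc3)c(Br)c2)[C@H]1COCc1ccccc1 | intermediate
29 | (3R,6S,7R)-6-[4-(benzyloxy)-3-bromo-5-methoxyphenyl]-7-[(benzyloxy)methyl]-1,5-dioxaspiro[2.4]heptane (epoxide oxygen trans to the benzyloxymethyl group) | C1O[C@@]12CO[C@H](c3cc(OC)c(OCc4ccccc4)c(Br)c3)[C@H]2COCc1ccccc1 | intermediate
30 | 5-bromo-2-methoxyphenol | COc1ccc(Br)cc1O | starting material
31 | 2-(benzyloxy)-4-bromo-1-methoxybenzene | COc1ccc(Br)cc1OCc1ccccc1 | intermediate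
32 | [3-(benzyloxy)-4-methoxyphenyl]magnesium bromide | COc1ccc([Mg]Br)cc1OCc1ccccc1 | intermediate (not isolated)
33 | (3S,4R,5S)-5-[4-(benzyloxy)-3-bromo-5-methoxyphenyl]-3-[3-(benzyloxy)-4-methoxybenzyl]-4-[(benzyloxy)methyl]tetrahydrofuran-3-ol | COc1ccc(C[C@@]2(O)CO[C@H](c3cc(OC)c(OCc4ccccc4)c(Br)c3)[C@H]2COCc2ccccc2)cc1OCc1ccccc1 | intermediate
34 | (3S,4R,5S)-3-[3-(benzyloxy)-4-methoxybenzyl]-5-[4-(benzyloxy)-3-methoxy-5-(4,4,5,5-tetramethyl-1,3,2-dioxaborolan-2-yl)phenyl]-4-[(benzyloxy)methyl]tetrahydrofuran-3-ol | COc1ccc(C[C@@]2(O)CO[C@H](c3cc(OC)c(OCc4ccccc4)c(B4OC(C)(C)C(C)(C)O4)c3)[C@H]2COCc2ccccc2)cc1OCc1ccccc1 | intermediate (not isolated)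
35 | hexabenzyl ether of the target: tetrahydrofuran (2S,3R,4S) and tetralin (1'S,2'S,3'S) halves joined ring C to ring D; C4–OH, C3'–OH and C2'–CH2OH free | COc1ccc(C[C@@]2(O)CO[C@H](c3cc(OC)c(OCc4ccccc4)c(-c4cc([C@H]5c6cc(OCc7ccccc7)c(OC)cc6C[C@@](O)(COCc6ccccc6)[C@@H]5CO)cc(OC)c4OCc4ccccc4)c3)[C@H]2COCc2ccccc2)cc1OCc1ccccc1 | intermediate
36 | CNP0252244.1: (2S,3R,4S)-tetrahydrofuran and (1'S,2'S,3'S)-tetralin halves joined by the ring C–ring D biaryl bond | COc1ccc(C[C@@]2(O)CO[C@H](c3cc(OC)c(O)c(-c4cc([C@H]5c6cc(O)c(OC)cc6C[C@@](O)(CO)[C@@H]5CO)cc(OC)c4O)c3)[C@H]2CO)cc1O | target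

## Step count and least certain steps

Total: 21 steps. Longest linear sequence: 10 steps (6 → 7 → 10 → 11 → 14 → 15 → 16 → 18 → 19 → 35 → 36).

**Step 10 (key step).** Three processes could defeat it:
- 1,2-hydrosilylation of the α-alkoxy ketone ahead of hydrocupration of the hindered diaryl acrylate, which would leave an alcohol that cannot close the ring;
- proton transfer from the acidic benzylic ketone position to the copper enolate before the aldol;
- incomplete discrimination between rings B and D, or hydride delivery to the opposite face with the ligand hand as written.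

Fallback: from ketal 15, copper hydride conjugate reduction with the same ligand and t-BuOH as proton source gives saturated ester F1, with C1' set and no ketone present. LDA and then CBr4 give bromo ester F2, and acid hydrolysis of the ketal gives bromo keto ester F3. SmI2 (divalent samarium) in THF at −78 °C then effects an intramolecular Reformatsky reaction, which again forms the C2' enolate regiospecifically and closes the ring through a chelated chair to 18, where the route is rejoined.

**Step 17.** The C3 substituent and the C2 aryl group shield opposite faces of the exocyclic alkene, so facial discrimination in the epoxidation may be incomplete.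

Fallback: from diol 27, reagent-controlled Sharpless epoxidation of the 2-substituted allylic alcohol (Ti(OiPr)4, L-(+)-diethyl tartrate, t-BuOOH, CH2Cl2, −20 °C) gives epoxy diol F4, with oxygen delivered to the face that corresponds to the (S) carbinol at C4. Copper-catalysed opening with Grignard reagent 32 at the epoxide CH2 gives triol F5. Brief treatment with BF3·OEt2 at −20 °C closes the tetrahydrofuran through the benzylic cation to 33, replacing steps 16, 17 and 19. That acid step must be stopped early, because ring A is then present and could attack the cation to form a tetralin.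

**Step 14.** Enantiofacial control may be insufficient with an allylchromium that carries both an ester and an alkoxymethyl group, the unligated background addition may compete, and the ligand hand is assigned only by analogy.

Fallback: the allylation is run without a chiral ligand as a zinc Barbier reaction (Zn, THF/aq. NH4Cl). It gives hydroxy ester 25 with its enantiomer F6 and, after lactonisation, lactone 26 with its enantiomer F7; DIBAL-H gives diol 27 with its enantiomer F8. The racemic diol is submitted to the Sharpless epoxidation described under step 17: 27 gives epoxy diol F4 and F8 gives the diastereomeric epoxy diol F9, which is removed by chromatography. F4 is carried through triol F5 to 33 as above. Absolute configuration then comes from the tartrate, at the cost of half the material.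

**Step 5.** Ester 8 is enolisable, so proton transfer to the enediolate and self-condensation of the ester could compete with C-acylation.

Fallback: from acid 7, oxalyl chloride gives acid chloride F10 and diazomethane gives diazoketone F11. Acid-catalysed O–H insertion into benzyl alcohol (BF3·OEt2, BnOH, CH2Cl2, 0 °C) then gives ketone 10.

## Further compounds

F1 | step 10 | ethyl (3S)-3-[4-(benzyloxy)-3-bromo-5-methoxyphenyl]-3-[5-(benzyloxy)-2-({2-[(benzyloxy)methyl]-1,3-dioxolan-2-yl}methyl)-4-methoxyphenyl]propanoate | CCOC(=O)C[C@@H](c1cc(OC)c(OCc2ccccc2)c(Br)c1)c1cc(OCc2ccccc2)c(OC)cc1CC1(COCc2ccccc2)OCCO1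
F2 | step 10 | ethyl 2-bromo-3-[4-(benzyloxy)-3-bromo-5-methoxyphenyl]-3-[5-(benzyloxy)-2-({2-[(benzyloxy)methyl]-1,3-dioxolan-2-yl}methyl)-4-methoxyphenyl]propanoate (both C2 epimers; diarylmethine centre as in F1) | CCOC(=O)C(Br)[C@@H](c1cc(OC)c(OCc2ccccc2)c(Br)c1)c1cc(OCc2ccccc2)c(OC)cc1CC1(COCc2ccccc2)OCCO1
F3 | step 10 | ethyl 2-bromo-3-[4-(benzyloxy)-3-bromo-5-methoxyphenyl]-3-{5-(benzyloxy)-2-[3-(benzyloxy)-2-oxopropyl]-4-methoxyphenyl}propanoate (both C2 epimers; diarylmethine centre as in F1) | CCOC(=O)C(Br)[C@@H](c1cc(OC)c(OCc2ccccc2)c(Br)c1)c1cc(OCc2ccccc2)c(OC)cc1CC(=O)COCc1ccccc1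
F4 | step 17 | [(2S)-2-{(1R,2R)-1-[4-(benzyloxy)-3-bromo-5-methoxyphenyl]-3-(benzyloxy)-1-hydroxypropan-2-yl}oxiran-2-yl]methanol | OC[C@]1(CO1)[C@H](COCc1ccccc1)[C@@H](O)c1cc(OC)c(OCc2ccccc2)c(Br)c1
F5 | step 17 | (2S,3R,4R)-4-[4-(benzyloxy)-3-bromo-5-methoxyphenyl]-2-[3-(benzyloxy)-4-methoxybenzyl]-3-[(benzyloxy)methyl]butane-1,2,4-triol | COc1ccc(C[C@@](O)(CO)[C@H](COCc2ccccc2)[C@@H](O)c2cc(OC)c(OCc3ccccc3)c(Br)c2)cc1OCc1ccccc1
F6 | step 14 | methyl (3S,4S)-4-[4-(benzyloxy)-3-bromo-5-methoxyphenyl]-3-[(benzyloxy)methyl]-4-hydroxy-2-methylidenebutanoate (enantiomer of 25) | C=C(C(=O)OC)[C@@H](COCc1ccccc1)[C@H](O)c1cc(OC)c(OCc2ccccc2)c(Br)c1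
F7 | step 14 | (4S,5S)-5-[4-(benzyloxy)-3-bromo-5-methoxyphenyl]-4-[(benzyloxy)methyl]-3-methylidenedihydrofuran-2(3H)-one (enantiomer of 26) | C=C1C(=O)O[C@H](c2cc(OC)c(OCc3ccccc3)c(Br)c2)[C@@H]1COCc1ccccc1
F8 | step 14 | (1S,2S)-1-[4-(benzyloxy)-3-bromo-5-methoxyphenyl]-2-[(benzyloxy)methyl]-3-methylidenebutane-1,4-diol (enantiomer of 27) | C=C(CO)[C@@H](COCc1ccccc1)[C@H](O)c1cc(OC)c(OCc2ccccc2)c(Br)c1
F9 | step 14 | [(2S)-2-{(1S,2S)-1-[4-(benzyloxy)-3-bromo-5-methoxyphenyl]-3-(benzyloxy)-1-hydroxypropan-2-yl}oxiran-2-yl]methanol (diastereomer of F4) | OC[C@]1(CO1)[C@@H](COCc1ccccc1)[C@H](O)c1cc(OC)c(OCc2ccccc2)c(Br)c1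
F10 | step 5 | 2-[4-(benzyloxy)-2-bromo-5-methoxyphenyl]acetyl chloride | COc1cc(CC(=O)Cl)c(Br)cc1OCc1ccccc1
F11 | step 5 | 1-[4-(benzyloxy)-2-bromo-5-methoxyphenyl]-3-diazopropan-2-one | COc1cc(CC(=O)C=[N+]=[N-])c(Br)cc1OCc1ccccc1
A1 | alternative 1 | tri-O-benzyl ether of the target (benzyl on the ring D, ring A and ring B phenols) | COc1cc(cc(-c2cc([C@H]3OC[C@](O)(Cc4ccc(OC)c(OCc5ccccc5)c4)[C@@H]3CO)cc(OC)c2O)c1OCc1ccccc1)[C@H]1c2cc(OCc3ccccc3)c(OC)cc2C[C@@](O)(CO)[C@@H]1CO
A2 | alternative 2 | bis-pivalate of the target (pivalate on the ring C and ring A phenols) | COc1cc(cc(-c2cc([C@H]3OC[C@](O)(Cc4ccc(OC)c(OC(=O)C(C)(C)C)c4)[C@@H]3CO)cc(OC)c2OC(=O)C(C)(C)C)c1O)[C@H]1c2cc(O)c(OC)cc2C[C@@](O)(CO)[C@@H]1CO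
A3 | alternative 3 | trans-2-aryl-3-(hydroxymethyl)-4-benzylidenetetrahydrofuran carrying the dioxolane-masked biaryl | COc1cc(cc(-c2cc(C3OCCO3)cc(OC)c2OCc2ccccc2)c1OCc1ccccc1)[C@H]1OC/C(=C/c2ccc(OC)c(OCc3ccccc3)c2)[C@@H]1CO
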